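The ratio of Thursday's reading of target to Monday's at 12.0 h was 1.01, although Thursday's run held 2.22 times Monday's substrate. At that reading, then, the percentage did not follow the substrate charge beyond the scatter, so I reckoned the flask, whose charge lay between those two and whose reagent matched theirs, from that pair.

| flask | substrate | reagent in the second phase | remark | time | volume of the second phase over the first |
|---|---|---|---|---|---|
| Monday's | 0.54 M | 0.88 M | run made earlier |  |  |
| Thursday's | 1.2 M | 0.88 M | run made earlier |  |  |
| Wednesday's | 0.80 M | 1.8 M | run made earlier |  |  |
| flask | 0.80 M | 0.880 M |  | 10 h | 1.0 |

| Monday's: time / h | Monday's: target / % | Thursday's: time / h | Thursday's: target / % | Wednesday's: time / h | Wednesday's: target / % |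
|---|---|---|---|---|---|
| 1.00 | 12.8 | 1.50 | 15.2 | 1.50 | 25.6 |
| 2.00 | 22.2 | 4.00 | 18.7 | 4.00 | 18.8 |
| 5.00 | 19.6 | 8.00 | 12.6 | 8.00 | 7.9 |
| 12.0 | 9.6 | 12.0 | 9.7 | 12.0 | 4.3 |

(each reading ± 0.3 percentage points)

- in the second phase: reagent in the second phase; everything else is in the first
- charges count per volume of the first phase; a concentration in a rate is the amount of a species over the volume of its own phase; every rate counts per litre of the first phase
- the earlier runs hold the two phases in the same ratio of volumes as the flask asked about

* amount of target at 10 h, in percent of the substrate charged
* the change that raises the amount of target at 10 h, in percent of the substrate charged most ("none" if none brings more than 2 percentage points) (teal / green / none)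
* amount of target at 10 h, in percent of the substrate charged, after green

I had to walk back from 12.0 h to 10 h. Monday's readings from 5.00 h gave 0.102 h⁻¹, and Thursday's from 8.00 h gave 0.0654 h⁻¹. I called this the fade constant: the logarithm of the ratio of two readings of target past its peak, over the time between them, an apparent first-order rate constant that belongs to its stretch of time.

Walking back gave two independent figures for the flask, 11.8 % from Monday's run and 11.1 % from Thursday's. They parted by 0.70 percentage points, so I looked for the one that cheated. Thursday's fade constant from 4.00 h to 8.00 h was 0.0987 h⁻¹, larger than on its last stretch, so Thursday's fade slowed with time. Monday's constant reached back to 5.00 h, so I took its figure to read high. But Thursday's came from a heavier charge, so I committed to their mean, 11.4 %.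

Green meant 1.76 M of reagent, close to Wednesday's 1.8 M. Wednesday's fade constant, 0.152 h⁻¹, walked back from 12.0 h gave 5.83 %, a loss of 5.6 points. For teal I had no run, but 10 h lay later than the highest reading of each run, so I expected no gain and answered none.

The forecast gave 11.5 %, 6 % after green and none as the best change, holding that “Faster transfer can only speed the process”.

The flask gave 11.6 % and 6.06 % after green; teal moved target by −1.3 points and green by −5.6 points, so the best change was none.

    reagent in the reaction phase ⇌ reagent in the second phase, rate k1*([reagent in the reaction phase] - [reagent in the second phase]/K1) per volume of the first phase (partition coefficient = 0.700, kL = 1.00 × 10⁻⁴ s⁻¹)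
    substrate + reagent in the reaction phase ⇌ target (K = 3.10 M⁻¹, k = 3.60 × 10⁻⁴ M⁻¹ s⁻¹)
    reagent in the reaction phase + target → over-reacted product (k = 3.30 × 10⁻⁴ M⁻¹ s⁻¹)
    reagent in the reaction phase + target → over-reaction product (k = 1.20 × 10⁻⁴ M⁻¹ s⁻¹)

In the flask the fade constant was 0.0986 h⁻¹ from 5.00 h to 10 h and 0.0668 h⁻¹ from there to 20.0 h, slower, as Thursday's had been; green's flask stood at 6.06 % against the 5.83 % from Wednesday's fade. Two steps acting together hold the flask's target down: the reverse step, target to substrate and reagent in the reaction phase, is the largest single effect, and the step to over-reacted product is a part of it. Against 11.6 % in the flask at 10 h, target stood at 25.2 % in the run without the step to over-reacted product and at 31.8 % in the run without the reverse step.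

(The runs were computed for substances that don't exist; the scatter is artificial.)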